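The numbering runs as follows: ring C1 (acyloxy CH), C2 (ketone), C3–C4 (ring oxirane, methyl on C3), C5, C6; chain C7 (oxirane carbon), C14 (its CH2), C8 (enone carbonyl), C9–C11. The feature exploited is that the C1 oxygen, C1, C6, C7 and C8 can form a trans-fused α-methylene-γ-butyrolactone (C7=C14) whose carbonyl carbon is carbon monoxide. One palladium-catalysed cyclocarbonylation makes O–C8 and C7–C8 and closes this ring. Its precursor is a trans-2-ethynylcyclohexenol with a free C1 hydroxyl, a C6 ethynyl group, a C2 PMB ether and C3=C4 already present. The rigid lactone then controls C7, the axial C2 ether controls C3/C4, and an alkenyllithium opens the lactone, freeing C1–OH for the isovalerate.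

Key step: step 9

Remark on numbering: the target numbering above is used for every intermediate.

Assumption: 9-amino-9-deoxy-epi-quinine is taken to deliver the (1S,6S)-oxirane 2. Should its sense be opposite, the quinidine-derived pseudoenantiomer is used and nothing else changes.

Design notes:
- **C3=C4 installed early.** It is introduced at the epoxy-ketone stage, where C3 carries the only enolisable hydrogens. After lactone formation a C2 ketone could also enolise towards C1.
- **An sp2 C3.** It avoids a racemic C3 centre in the enantioselective step and an axial methyl group in the reactive conformer of 14.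
- **Ring oxirane made at the C2 ether stage.** Nucleophilic epoxidation of a C2 enone would attack anti to the C6 chain and give the wrong C3/C4 configuration.

Step 1
Reactants: 1 cyclohex-2-en-1-one
Product: 2 (1S,6S)-7-oxabicyclo[4.1.0]heptan-2-one
Conditions: 9-amino-9-deoxy-epi-quinine (10 mol %), CF3CO2H (20 mol %), 50% aq H2O2 (1.5 equiv), dioxane, 30 °C
Reagents that add atoms: hydrogen peroxide, OO
Why: Iminium-catalysed Weitz–Scheffer epoxidation, a known catalytic asymmetric epoxidation of cyclic enones, in which the chiral primary amine salt condenses with the enone, its protonated quinuclidine guides hydrogen peroxide to one face of C6, and closure of the peroxy-enamine sets C1 and C6 together as a cis-oxirane.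

Step 2
Reactants: 2 (1S,6S)-7-oxabicyclo[4.1.0]heptan-2-one
Product: 4 (1S,6S)-3-methyl-7-oxabicyclo[4.1.0]heptan-2-one as C3 epimers, via lithium enolate 3 (not isolated)
Conditions: LiN(iPr)2 (1.05 equiv), THF, −78 °C; MeI (1.5 equiv), −78 → −20 °C
Reagents that add atoms: iodomethane, CI
Why: Kinetic enolate alkylation, in which the oxirane C1–H cannot enolise because that would place a double bond on the three-membered ring, so deprotonation and methylation occur only at C3, whose configuration is irrelevant since it becomes sp2 in the next step.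

Step 3
Reactants: 4 (1S,6S)-3-methyl-7-oxabicyclo[4.1.0]heptan-2-one as C3 epimers
Product: 6 (1S,6S)-3-methyl-2-(trimethylsilyloxy)-7-oxabicyclo[4.1.0]hept-2-ene, via lithium enolate 5 (not isolated)
Conditions: LiN(iPr)2 (1.2 equiv), THF, −78 °C; Me3SiCl (1.5 equiv), −78 → 0 °C
Reagents that add atoms: chlorotrimethylsilane, C[Si](C)(C)Cl
Why: Regiospecific enolate O-silylation, in which C3–H is the only enolisable hydrogen left, so both C3 epimers converge on one tetrasubstituted silyl enol ether.

Step 4
Reactants: 6 (1S,6S)-3-methyl-2-(trimethylsilyloxy)-7-oxabicyclo[4.1.0]hept-2-ene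
Product: 7 (1S,6S)-3-methyl-7-oxabicyclo[4.1.0]hept-3-en-2-one
Conditions: Pd(OAc)2 (1.05 equiv), MeCN, 23 °C; filtration, used directly
Reagents that add atoms: none
Why: Saegusa–Ito oxidation, known for silyl enol ethers of α,β-epoxy ketones, in which palladation at C3 and syn β-hydride elimination of a ring C4 hydrogen give the endocyclic 2-methyl enone under neutral conditions, and the base-sensitive product (deprotonation at C5 would open the oxirane and aromatise the ring) is carried on at once.

Step 5
Reactants: 7 (1S,6S)-3-methyl-7-oxabicyclo[4.1.0]hept-3-en-2-one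
Product: 8 (1R,2R,6S)-3-methyl-7-oxabicyclo[4.1.0]hept-3-en-2-ol
Conditions: NaBH4 (1.1 equiv), CeCl3·7H2O (1.1 equiv), MeOH, −78 °C
Reagents that add atoms: none
Why: Luche reduction, in which the hard cerium-modified borohydride adds 1,2 to the nearly planar epoxy enone from the face opposite the oxirane oxygen (steric shielding plus Felkin–Anh alignment anti to the C1–O bond), which sets C2 with its hydroxyl cis to the oxirane.

Step 6
Reactants: 8 (1R,2R,6S)-3-methyl-7-oxabicyclo[4.1.0]hept-3-en-2-ol
Product: 10 (1S,2R,6S)-2-[(4-methoxybenzyl)oxy]-3-methyl-7-oxabicyclo[4.1.0]hept-3-ene, via sodium alkoxide 9 (not isolated)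
Conditions: NaH (1.2 equiv), THF/DMF, 0 °C; 4-MeOC6H4CH2Cl (1.2 equiv), Bu4NI (5 mol %), 0 → 23 °C
Reagents that add atoms: 4-methoxybenzyl chloride, COc1ccc(CCl)cc1
Why: Williamson etherification, in which the alkoxide is cis to the oxirane and cannot reach the backside of C1, so no Payne rearrangement competes, and the PMB ether is chosen because it cannot migrate to a neighbouring alkoxide and is removed later under neutral oxidation.

Step 7
Reactants: 10 (1S,2R,6S)-2-[(4-methoxybenzyl)oxy]-3-methyl-7-oxabicyclo[4.1.0]hept-3-ene; 11 trimethylsilylacetylene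
Product: 13 (1S,2R,6S)-2-[(4-methoxybenzyl)oxy]-3-methyl-6-[(trimethylsilyl)ethynyl]cyclohex-3-en-1-ol, via lithium trimethylsilylacetylide 12 (not isolated)
Conditions: 11 (2.5 equiv), n-BuLi (2.4 equiv), THF, −78 °C; BF3·OEt2 (2.4 equiv); then 10, −78 °C; aq NH4Cl
Reagents that add atoms: trimethylsilylacetylene 11, C#C[Si](C)(C)C
Why: Yamaguchi–Hirao alkynylation (BF3-assisted SN2 opening of an epoxide by a lithium acetylide, Fürst–Plattner course), in which attack is anti to the oxirane oxygen and goes to C6 because C1 is deactivated inductively by the adjacent C2 ether, so inversion at C6 sets the trans C1-hydroxyl/C6-alkynyl pair.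

Step 8
Reactants: 13 (1S,2R,6S)-2-[(4-methoxybenzyl)oxy]-3-methyl-6-[(trimethylsilyl)ethynyl]cyclohex-3-en-1-ol
Product: 14 (1S,2R,6S)-6-ethynyl-2-[(4-methoxybenzyl)oxy]-3-methylcyclohex-3-en-1-ol
Conditions: K2CO3 (0.2 equiv), MeOH, 23 °C
Reagents that add atoms: none
Why: Base-catalysed methanolysis of the alkynyl C–Si bond (protodesilylation), which touches neither the PMB ether nor any stereocentre.

Step 9
Reactants: 14 (1S,2R,6S)-6-ethynyl-2-[(4-methoxybenzyl)oxy]-3-methylcyclohex-3-en-1-ol; 15 carbon monoxide
Product: 16 (3aS,7R,7aS)-7-[(4-methoxybenzyl)oxy]-6-methyl-3-methylidene-3a,4,7,7a-tetrahydro-1-benzofuran-2(3H)-one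
Conditions: PdCl2 (5 mol %), SnCl2 (5 mol %), PPh3 (10 mol %), CO (8 atm), MeCN, 75 °C
Reagents that add atoms: carbon monoxide 15, [C-]#[O+]
Why: Divalent palladium, CO and the C1 hydroxyl form an alkoxycarbonylpalladium species (O–C8), the tethered alkyne inserts syn into the palladium–acyl bond (C7–C8), and protonolysis of the resulting alkenylpalladium by the HCl released earlier frees the C14 methylene and returns divalent palladium, so no oxidant is needed. The closest known reaction type is the PdCl2/SnCl2/phosphine cyclocarbonylation of homopropargylic alcohols to α-methylene-γ-butyrolactones, which includes the parent trans-2-ethynylcyclohexanol. The single new ring is closed by 5-exo-dig acylpalladation. No stereocentre is created, since the trans ring fusion is inherited from C1 and C6 as set in steps 1 and 7. The step needs chemoselective exo acylpalladation of the terminal alkyne in preference to 5-endo hydroalkoxylation, alkyne oligomerisation or reaction at C3=C4, and this is secured by the only free hydroxyl being homopropargylic, by CO pressure, and by the diequatorial C1/C6 half-chair being easy to reach because C3 is sp2 and carries no axial methyl group. The PMB ether and the trisubstituted alkene are spectators.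

Step 10
Reactants: 16 (3aS,7R,7aS)-7-[(4-methoxybenzyl)oxy]-6-methyl-3-methylidene-3a,4,7,7a-tetrahydro-1-benzofuran-2(3H)-one
Product: 17 (3R,3aR,7R,7aS)-7-[(4-methoxybenzyl)oxy]-6-methyl-3a,4,7,7a-tetrahydrospiro[1-benzofuran-3,2'-oxiran]-2-one
Conditions: t-BuOOH (5.5 M in decane, 3 equiv), LiOt-Bu (0.3 equiv), THF, −20 → 0 °C
Reagents that add atoms: tert-butyl hydroperoxide, CC(C)(C)OO
Why: Weitz–Scheffer epoxidation, in which the tert-butyl peroxide anion adds to C14 of the strongly electrophilic methylene lactone and the lactone enolate closes on oxygen from the C7 face that carries only the axial C6 hydrogen, the other face being flanked by C5, which sets C7 (R), while the electron-rich C3=C4 bond is inert to a nucleophilic oxidant.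

Step 11
Reactants: 17 (3R,3aR,7R,7aS)-7-[(4-methoxybenzyl)oxy]-6-methyl-3a,4,7,7a-tetrahydrospiro[1-benzofuran-3,2'-oxiran]-2-one
Product: 18 bis-epoxy lactone (17 carrying a C3–C4 oxirane anti to the C2 ether and syn to C7)
Conditions: mCPBA (1.3 equiv), CH2Cl2/aq phosphate buffer (pH 7.5), 0 °C
Reagents that add atoms: 3-chloroperoxybenzoic acid, OOC(=O)c1cccc(Cl)c1
Why: Prilezhaev epoxidation, in which the peracid picks the only electron-rich alkene and, since the trans ring fusion locks the C2 ether pseudoaxial on one face, approaches C3=C4 from the opposite face, which sets C3 and C4 syn to the C6 side chain as in the target.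

Step 12
Reactants: 19 2-methylbut-3-yn-2-ol
Product: 20 (E)-2-methyl-4-(tributylstannyl)but-3-en-2-ol
Conditions: Bu3SnH (1.05 equiv), PdCl2(PPh3)2 (1 mol %), THF, 23 °C
Reagents that add atoms: tributylstannane, CCCC[SnH](CCCC)CCCC
Why: Palladium-catalysed syn hydrostannylation of a terminal alkyne, in which the bulky tertiary carbinol sends tin to the terminal carbon and gives the (E)-alkenylstannane.

Step 13
Reactants: 18 bis-epoxy lactone; 20 (E)-2-methyl-4-(tributylstannyl)but-3-en-2-ol
Product: 22 hydroxy enone (free C1 hydroxyl; C8 now the ketone of an (E)-4-hydroxy-4-methylpent-2-enoyl group on C7), via dilithio alkenyl alkoxide 21 (not isolated)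
Conditions: 20 (1.3 equiv), n-BuLi (2.6 equiv), THF, −78 → −30 °C; then 18, −78 °C; AcOH, −78 °C
Reagents that add atoms: (E)-2-methyl-4-(tributylstannyl)but-3-en-2-ol 20, CCCC[Sn](CCCC)(CCCC)/C=C/C(C)(C)O
Why: Tin–lithium exchange followed by acyl substitution of a lactone by an alkenyllithium, in which the exchange keeps the E geometry, the tetrahedral lithium hemiketal alkoxide persists at −78 °C so that only one addition occurs, and the acidic quench releases the conjugated enone and the free C1 hydroxyl without touching C7.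

Step 14
Reactants: 22 hydroxy enone; 23 3-methylbutanoic anhydride
Product: 24 C1 3-methylbutanoate of 22
Conditions: (Me2CHCH2CO)2O (1.5 equiv), DMAP (0.2 equiv), pyridine, CH2Cl2, 0 → 23 °C
Reagents that add atoms: 3-methylbutanoic anhydride 23, CC(C)CC(=O)OC(=O)CC(C)C
Why: DMAP-catalysed acylation with an anhydride, in which the secondary equatorial C1 hydroxyl reacts, the tertiary C11 carbinol does not, and the conjugated open hydroxy enone is drained from any hemiketal form.

Step 15
Reactants: 24 C1 3-methylbutanoate of 22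
Product: 25 C2 alcohol (24 without the PMB group)
Conditions: DDQ (1.5 equiv), CH2Cl2/pH 7 buffer, 0 °C
Reagents that add atoms: none
Why: Oxidative PMB cleavage with DDQ (hydride abstraction from the electron-rich benzylic position, then hydrolysis), which runs at neutral pH so that neither Payne rearrangement of the trans epoxy alcohol nor acyl migration from C1 to C2 is triggered.

Step 16
Reactants: 25 C2 alcohol
Product: 26 target CNP0292003.1
Conditions: Dess–Martin periodinane (1.5 equiv), pyridine (5 equiv), CH2Cl2, 0 → 23 °C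
Reagents that add atoms: none
Why: Dess–Martin oxidation, a mild non-basic oxidation of the secondary C2 alcohol that gives the epoxy ketone without epimerising C1, whose ester is equatorial, and leaves the tertiary alcohol, both oxiranes and the enone untouched.

Compound list
1 | cyclohex-2-en-1-one | O=C1C=CCCC1 | starting material
2 | (1S,6S)-7-oxabicyclo[4.1.0]heptan-2-one | O=C1CCC[C@@H]2O[C@@H]21 | intermediate
3 | lithium enolate of 2 (C2=C3) | [Li]OC1=CCC[C@@H]2O[C@@H]21 | intermediate
4 | (1S,6S)-3-methyl-7-oxabicyclo[4.1.0]heptan-2-one, C3 epimers (centre erased in step 3) | O=C1C(C)CC[C@@H]2O[C@@H]21 | intermediate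
5 | lithium enolate of 4 (C2=C3) | [Li]OC1=C(C)CC[C@@H]2O[C@@H]21 | intermediate
6 | (1S,6S)-3-methyl-2-(trimethylsilyloxy)-7-oxabicyclo[4.1.0]hept-2-ene | C[Si](C)(C)OC1=C(C)CC[C@@H]2O[C@@H]21 | intermediate
7 | (1S,6S)-3-methyl-7-oxabicyclo[4.1.0]hept-3-en-2-one | O=C1C(C)=CC[C@@H]2O[C@@H]21 | intermediate
8 | (1R,2R,6S)-3-methyl-7-oxabicyclo[4.1.0]hept-3-en-2-ol, hydroxyl cis to the oxirane oxygen | O[C@@H]1C(C)=CC[C@@H]2O[C@@H]21 | intermediate
9 | sodium alkoxide of 8 | [Na+].[O-][C@@H]1C(C)=CC[C@@H]2O[C@@H]21 | intermediate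
10 | (1S,2R,6S)-2-[(4-methoxybenzyl)oxy]-3-methyl-7-oxabicyclo[4.1.0]hept-3-ene | COc1ccc(CO[C@@H]2C(C)=CC[C@@H]3O[C@@H]32)cc1 | intermediate
11 | trimethylsilylacetylene | C#C[Si](C)(C)C | starting material
12 | lithium trimethylsilylacetylide | [Li]C#C[Si](C)(C)C | intermediate
13 | (1S,2R,6S)-2-[(4-methoxybenzyl)oxy]-3-methyl-6-[(trimethylsilyl)ethynyl]cyclohex-3-en-1-ol | O[C@@H]1[C@H](OCc2ccc(OC)cc2)C(C)=CC[C@H]1C#C[Si](C)(C)C | intermediate
14 | (1S,2R,6S)-6-ethynyl-2-[(4-methoxybenzyl)oxy]-3-methylcyclohex-3-en-1-ol (C1 hydroxyl trans to ethynyl, cis to the C2 ether) | O[C@@H]1[C@H](OCc2ccc(OC)cc2)C(C)=CC[C@H]1C#C | intermediate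
15 | carbon monoxide | [C-]#[O+] | starting material
16 | (3aS,7R,7aS)-7-[(4-methoxybenzyl)oxy]-6-methyl-3-methylidene-3a,4,7,7a-tetrahydro-1-benzofuran-2(3H)-one (trans-fused) | C=C1C(=O)O[C@@H]2[C@H](OCc3ccc(OC)cc3)C(C)=CC[C@@H]12 | intermediate
17 | (3R,3aR,7R,7aS)-7-[(4-methoxybenzyl)oxy]-6-methyl-3a,4,7,7a-tetrahydrospiro[1-benzofuran-3,2'-oxiran]-2-one (oxirane oxygen on the face of the C6 hydrogen) | O=C1O[C@@H]2[C@H](OCc3ccc(OC)cc3)C(C)=CC[C@H]2[C@@]14CO4 | intermediate
18 | bis-epoxy lactone: 17 with a C3–C4 oxirane anti to the C2 ether; (1S,2S,3S,4S,6R,7R) in target numbering | O=C1O[C@@H]2[C@H](OCc3ccc(OC)cc3)[C@@]5(C)O[C@H]5C[C@H]2[C@@]14CO4 | intermediate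
19 | 2-methylbut-3-yn-2-ol | CC(C)(O)C#C | starting material
20 | (E)-2-methyl-4-(tributylstannyl)but-3-en-2-ol | CCCC[Sn](CCCC)(CCCC)/C=C/C(C)(C)O | intermediate
21 | (E)-dilithio alkenyl alkoxide from 20 | [Li]/C=C/C(C)(C)O[Li] | intermediate
22 | hydroxy enone: C1 alcohol, C2 PMB ether, C3–C4 oxirane, C7 oxirane bearing the (E)-4-hydroxy-4-methylpent-2-enoyl group; (1S,2S,3S,4S,6R,7R) in target numbering | O[C@@H]1[C@H](OCc2ccc(OC)cc2)[C@@]3(C)O[C@H]3C[C@H]1[C@]4(C(=O)/C=C/C(C)(C)O)CO4 | intermediate
23 | 3-methylbutanoic anhydride | CC(C)CC(=O)OC(=O)CC(C)C | starting material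
24 | C1 3-methylbutanoate of 22 | CC(C)CC(=O)O[C@@H]1[C@H](OCc2ccc(OC)cc2)[C@@]3(C)O[C@H]3C[C@H]1[C@]4(C(=O)/C=C/C(C)(C)O)CO4 | intermediate
25 | C2 alcohol: 24 without PMB, hydroxyl cis to the C1 ester and trans to the ring oxirane | CC(C)CC(=O)O[C@@H]1[C@H](O)[C@@]3(C)O[C@H]3C[C@H]1[C@]4(C(=O)/C=C/C(C)(C)O)CO4 | intermediate
26 | CNP0292003.1; (1S,3S,4S,6R,7R) in target numbering | CC(C)CC(=O)O[C@@H]1C(=O)[C@@]2(C)O[C@H]2C[C@H]1[C@]1(C(=O)/C=C/C(C)(C)O)CO1 | target

Total step count: 16. Longest linear sequence: 15 (steps 1–11 and 13–16).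

Steps most likely to fail

Step 9. What may go wrong is slow alkoxycarbonylation of the hindered secondary alcohol, competing cycloisomerisation of the alkynol, or ionisation of the allylic ether at 75 °C. The fallback leaves carbonylation aside and builds the same lactone by the classical malonate route, setting out from oxirane 10 and returning at 16. Sodium diethyl malonate (EtOH, reflux) opens 10 at C6 with inversion, and the C1 alkoxide closes onto one ester to give the α-ethoxycarbonyl lactone F1. LiOH followed by acidification gives the α-carboxy lactone F2. Aqueous formaldehyde and Et2NH, then NaOAc/AcOH, bring about decarboxylative Mannich methylenation to 16.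

Step 10. What may go wrong is poor facial selectivity in the oxirane closure, or attack of the peroxide anion at the lactone carbonyl. The fallback replaces oxygen transfer by dihydroxylation and displacement, setting out from 16 and returning at 18. mCPBA first epoxidises C3=C4 to the epoxy methylene lactone F3. OsO4 (cat.)/NMO then osmylates the remaining alkene from the C6–H face to the C7,C14-diol F4. MsCl/Et3N at −20 °C gives the primary mesylate F5, and DBU in CH2Cl2 closes the oxirane by attack of the C7 oxygen on C14, so the C7–O bond set by osmium is kept.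

Step 13. What may go wrong is a second addition after premature collapse of the tetrahedral intermediate, or opening of an oxirane by the organolithium. The fallback lowers the oxidation level first, setting out from 18 and returning at 22. i-Bu2AlH (CH2Cl2, −78 °C) gives the lactol F6. Excess 21 adds to its open aldehyde form to give the C8 allylic alcohol F7 (C8 epimers, inconsequential). MnO2 then oxidises only this secondary allylic alcohol to 22.

Further compounds
F1 | step 9 | ethyl (3aS,7R,7aS)-7-[(4-methoxybenzyl)oxy]-6-methyl-2-oxo-2,3,3a,4,7,7a-hexahydro-1-benzofuran-3-carboxylate (C7 epimers) | CCOC(=O)C1C(=O)O[C@@H]2[C@H](OCc3ccc(OC)cc3)C(C)=CC[C@@H]12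
F2 | step 9 | corresponding lactone-3-carboxylic acid (C7 epimers) | OC(=O)C1C(=O)O[C@@H]2[C@H](OCc3ccc(OC)cc3)C(C)=CC[C@@H]12
F3 | step 10 | epoxy methylene lactone (16 with the C3–C4 oxirane anti to the C2 ether) | C=C1C(=O)O[C@@H]2[C@H](OCc3ccc(OC)cc3)[C@@]4(C)O[C@H]4C[C@@H]12
F4 | step 10 | C7,C14-diol of F3 (C7 hydroxyl on the face of the C6 hydrogen) | O=C1O[C@@H]2[C@H](OCc3ccc(OC)cc3)[C@@]5(C)O[C@H]5C[C@H]2[C@@]1(O)CO
F5 | step 10 | C14 methanesulfonate of F4 | O=C1O[C@@H]2[C@H](OCc3ccc(OC)cc3)[C@@]5(C)O[C@H]5C[C@H]2[C@@]1(O)COS(C)(=O)=O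
F6 | step 13 | lactol from 18 (C8 anomers) | OC1O[C@@H]2[C@H](OCc3ccc(OC)cc3)[C@@]5(C)O[C@H]5C[C@H]2[C@@]14CO4
F7 | step 13 | C8 allylic alcohol corresponding to 22 (C8 epimers) | O[C@@H]1[C@H](OCc2ccc(OC)cc2)[C@@]3(C)O[C@H]3C[C@H]1[C@]4(C(O)/C=C/C(C)(C)O)CO4
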